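The cyclopentene ring is traced back to a six-membered thiane 1,1-dioxide: its trisubstituted C(Et)=CH double bond is exactly what a Ramberg–Bäcklund contraction leaves when SO2 is excised from between the ethyl-bearing carbon and the CH2 next to the CHMe centre. The sulfur atom first serves as the tether of an intramolecular Diels–Alder reaction of a sulfide-linked tetraenyl enal, which builds the cyclohexene, both quaternary carbons and the trans ring fusion, steered by two (S)-configured tether centres taken from the captopril side-chain acid and methyl (R)-2-bromobutanoate. The contraction then delivers the target directly from the trans-fused bicyclic sulfone acid.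

Key step: step 12

Remark: compounds 1, 2, 7 and 10 are taken as catalogue compounds; the bicyclic intermediates are numbered as 1H-isothiochromenes (C1 = CHEt, S2, C3 = CH2, C4 = CHMe, C4a and C8a = ring fusion, C7 and C8 = quaternary carbons).

Step 1
Reactants: 1 (S)-3-(acetylsulfanyl)-2-methylpropanoic acid; 2 methyl (R)-2-bromobutanoate
Product: 4 (S)-3-{[(S)-1-methoxy-1-oxobutan-2-yl]sulfanyl}-2-methylpropanoic acid, via thiolate 3 (not isolated)
Conditions: NaOMe (2.0 equiv), degassed MeOH, 0 °C; then 2, 0 °C to rt; aq. HCl work-up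
Reagents that add atoms: methyl (R)-2-bromobutanoate (compound 2), CC[C@@H](Br)C(=O)OC
Why: Methoxide unmasks the thiolate from the thioacetate and this soft nucleophile displaces the secondary α-bromide by SN2 substitution (sulfide formation) with inversion, which sets the (S)-configured carbon–sulfur centre, while exactly two equivalents of base leave no free methoxide that could epimerise the product.

Step 2
Reactants: 4 (S)-3-{[(S)-1-methoxy-1-oxobutan-2-yl]sulfanyl}-2-methylpropanoic acid
Product: 5 methyl (S)-2-{[(S)-3-hydroxy-2-methylpropyl]sulfanyl}butanoate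
Conditions: BH3·SMe2, THF, 0 °C to rt; then MeOH
Reagents that add atoms: none
Why: Borane reduces the carboxylic acid through its acyloxyborane much faster than it touches the methyl ester (chemoselective borane reduction), and neither stereocentre is involved.

Step 3
Reactants: 5 methyl (S)-2-{[(S)-3-hydroxy-2-methylpropyl]sulfanyl}butanoate
Product: 6 methyl (S)-2-{[(S)-2-methyl-3-oxopropyl]sulfanyl}butanoate
Conditions: (COCl)2, DMSO, CH2Cl2, −78 °C; then i-Pr2NEt, −78 to 0 °C
Reagents that add atoms: none
Why: The Swern oxidation tolerates dialkyl sulfides and, with a hindered amine at low temperature, should deliver the α-methyl aldehyde without epimerisation or β-elimination of thiolate.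

Step 4
Reactants: 6 methyl (S)-2-{[(S)-2-methyl-3-oxopropyl]sulfanyl}butanoate; 7 2-(triphenylphosphoranylidene)propanal
Product: 8 methyl (S)-2-{[(2S,3E)-2,4-dimethyl-5-oxopent-3-en-1-yl]sulfanyl}butanoate
Conditions: 7 (1.2 equiv), toluene, 80 °C
Reagents that add atoms: 2-(triphenylphosphoranylidene)propanal (compound 7), CC(C=O)=P(c1ccccc1)(c1ccccc1)c1ccccc1
Why: The Wittig reaction of the stabilised, weakly basic formyl ylide gives the trisubstituted enal with E geometry and should not epimerise the adjacent methyl-bearing centre.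

Step 5
Reactants: 8 methyl (S)-2-{[(2S,3E)-2,4-dimethyl-5-oxopent-3-en-1-yl]sulfanyl}butanoate; 7 2-(triphenylphosphoranylidene)propanal
Product: 9 methyl (S)-2-{[(2S,3E,5E)-2,4,6-trimethyl-7-oxohepta-3,5-dien-1-yl]sulfanyl}butanoate
Conditions: 7 (2 equiv), toluene, 110 °C
Reagents that add atoms: 2-(triphenylphosphoranylidene)propanal (compound 7), CC(C=O)=P(c1ccccc1)(c1ccccc1)c1ccccc1
Why: A second Wittig reaction with the same stabilised ylide on the less electrophilic enal needs more heat but again gives the E-configured trisubstituted double bond, the product dienal being too unreactive to be homologated further at a useful rate.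

Step 6
Reactants: 9 methyl (S)-2-{[(2S,3E,5E)-2,4,6-trimethyl-7-oxohepta-3,5-dien-1-yl]sulfanyl}butanoate; 10 diethyl [(E)-3-phenylprop-2-en-1-yl]phosphonate (diethyl cinnamylphosphonate)
Product: 11 methyl (S)-2-{[(2S,3E,5E,7E,9E)-2,4,6-trimethyl-10-phenyldeca-3,5,7,9-tetraen-1-yl]sulfanyl}butanoate
Conditions: 10, LiN(SiMe3)2, THF, −78 °C; then 9, −78 to 0 °C, dark
Reagents that add atoms: diethyl cinnamylphosphonate (compound 10), CCOP(=O)(C/C=C/c1ccccc1)OCC
Why: In this Horner–Wadsworth–Emmons reaction the allylic phosphonate anion adds to the aldehyde at low temperature faster than it can deprotonate the α-sulfanyl ester and gives the new disubstituted double bond with E geometry, completing the all-E tetraene.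

Step 7
Reactants: 11 methyl (S)-2-{[(2S,3E,5E,7E,9E)-2,4,6-trimethyl-10-phenyldeca-3,5,7,9-tetraen-1-yl]sulfanyl}butanoate
Product: 12 (S)-2-{[(2S,3E,5E,7E,9E)-2,4,6-trimethyl-10-phenyldeca-3,5,7,9-tetraen-1-yl]sulfanyl}butanal
Conditions: i-Bu2AlH (1.1 equiv), CH2Cl2, −78 °C; then MeOH, aq. potassium sodium tartrate
Reagents that add atoms: none
Why: At −78 °C i-Bu2AlH stops at the aluminium hemiacetal of the ester, so that work-up releases the aldehyde (partial ester reduction) with the polyene untouched, and the configurationally sensitive product is used at once.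

Step 8
Reactants: 12 (S)-2-{[(2S,3E,5E,7E,9E)-2,4,6-trimethyl-10-phenyldeca-3,5,7,9-tetraen-1-yl]sulfanyl}butanal; 7 2-(triphenylphosphoranylidene)propanal
Product: 13 (2E,4S)-2-methyl-4-{[(2S,3E,5E,7E,9E)-2,4,6-trimethyl-10-phenyldeca-3,5,7,9-tetraen-1-yl]sulfanyl}hex-2-enal
Conditions: 7 (1.5 equiv), CH2Cl2, 40 °C, BHT, dark
Reagents that add atoms: 2-(triphenylphosphoranylidene)propanal (compound 7), CC(C=O)=P(c1ccccc1)(c1ccccc1)c1ccccc1
Why: The Wittig reaction with the stabilised formyl ylide installs the E-configured α-methyl enal dienophile under nearly neutral conditions, which should preserve the (S)-configured sulfur-bearing centre.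

Step 9
Reactants: 13 (2E,4S)-2-methyl-4-{[(2S,3E,5E,7E,9E)-2,4,6-trimethyl-10-phenyldeca-3,5,7,9-tetraen-1-yl]sulfanyl}hex-2-enal
Product: 14 (1S,4S,4aS,7S,8R,8aS)-1-ethyl-4,5,7,8-tetramethyl-7-[(1E,3E)-4-phenylbuta-1,3-dien-1-yl]-3,4,4a,7,8,8a-hexahydro-1H-isothiochromene-8-carbaldehyde (trans-fused; 1-ethyl and 4-methyl equatorial)
Conditions: toluene (0.005 M), BHT (cat.), 110 °C, argon, dark
Reagents that add atoms: none
Why: The intramolecular Diels–Alder reaction should pass through the trans-fused chair-like transition state with the formyl group endo, in which allylic 1,3-strain against the C5 and C8 methyl groups keeps the 4-methyl and 1-ethyl groups of the two (S)-configured tether centres equatorial, so that these centres select the diene face and the E geometries of diene and dienophile fix C4a, C8a and the adjacent quaternary carbons C7 and C8 relative to them.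

Step 10
Reactants: 14 (1S,4S,4aS,7S,8R,8aS)-1-ethyl-4,5,7,8-tetramethyl-7-[(1E,3E)-4-phenylbuta-1,3-dien-1-yl]-3,4,4a,7,8,8a-hexahydro-1H-isothiochromene-8-carbaldehyde
Product: 16 (1S,4S,4aS,7S,8R,8aS)-1-ethyl-4,5,7,8-tetramethyl-7-[(1E,3E)-4-phenylbuta-1,3-dien-1-yl]-3,4,4a,7,8,8a-hexahydro-1H-isothiochromene-8-carbaldehyde 2,2-dioxide, via sulfoxide 15 (not isolated)
Conditions: (NH4)6Mo7O24·4H2O (10 mol %), 30% aq. H2O2, EtOH, 0 °C to rt
Reagents that add atoms: hydrogen peroxide, OO
Why: Hydrogen peroxide activated by (NH4)6Mo7O24 oxidises the sulfide through the sulfoxide to the sulfone (sulfide oxidation) far faster than it epoxidises unfunctionalised alkenes, so the diene and the ring alkene should survive.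

Step 11
Reactants: 16 (1S,4S,4aS,7S,8R,8aS)-1-ethyl-4,5,7,8-tetramethyl-7-[(1E,3E)-4-phenylbuta-1,3-dien-1-yl]-3,4,4a,7,8,8a-hexahydro-1H-isothiochromene-8-carbaldehyde 2,2-dioxide
Product: 17 (1S,4S,4aS,7S,8R,8aS)-1-ethyl-4,5,7,8-tetramethyl-7-[(1E,3E)-4-phenylbuta-1,3-dien-1-yl]-3,4,4a,7,8,8a-hexahydro-1H-isothiochromene-8-carboxylic acid 2,2-dioxide
Conditions: NaClO2, NaH2PO4, 2-methylbut-2-ene, t-BuOH/H2O, rt
Reagents that add atoms: sodium chlorite, [Na+].[O-]Cl=O
Why: The Pinnick oxidation converts hindered aldehydes without α-hydrogen cleanly into acids, and the large excess of 2-methylbut-2-ene removes hypochlorous acid before it can add to the diene.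

Step 12
Reactants: 17 (1S,4S,4aS,7S,8R,8aS)-1-ethyl-4,5,7,8-tetramethyl-7-[(1E,3E)-4-phenylbuta-1,3-dien-1-yl]-3,4,4a,7,8,8a-hexahydro-1H-isothiochromene-8-carboxylic acid 2,2-dioxide
Product: 20 22-nor-zyggomphic acid B, via bromosulfone 18 (not isolated), via episulfone 19 (not isolated)
Conditions: KOH/Al2O3, CBr2F2, t-BuOH/CH2Cl2, 0 °C to rt; then aq. HCl to pH 3
Reagents that add atoms: none
Why: KOH on Al2O3 deprotonates an α-carbon of the sulfone, the carbanion takes bromine from CBr2F2 to give 18, and a second deprotonation at the other α-carbon is followed by intramolecular 1,3-displacement of bromide to the episulfone 19, which loses SO2 to leave the C1=C3 double bond. This is the Ramberg–Bäcklund reaction in its in situ halogenation form, used as the known ring contraction of thiane 1,1-dioxides to cyclopentenes. The only ring closed is the thiirane 1,1-dioxide (3-exo-tet), and its collapse turns the six-membered sulfur-containing ring into the five-membered carbocycle by excision of the sulfur atom. No new stereocentre is formed: the ethyl-bearing sulfone centre, which served only to steer the cycloaddition, becomes sp2, and the remaining stereocentres (C4, C4a, C7, C8, C8a) have no acidic hydrogen, so the trans ring fusion is inherited from 17. The step needs positional selectivity for the alkene and chemoselectivity towards the diene: the alkene can only form between the two carbons that flanked sulfur, whichever of them is brominated, and CBr2F2 is chosen because it delivers no dihalocarbene that would cyclopropanate the alkenes, while the carboxylate, lacking an α-hydrogen, is a spectator.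

Compound list
1 | (S)-3-(acetylsulfanyl)-2-methylpropanoic acid | CC(=O)SC[C@@H](C)C(=O)O | starting material
2 | methyl (R)-2-bromobutanoate | CC[C@@H](Br)C(=O)OC | starting material
3 | (S)-2-methyl-3-sulfanylpropanoic acid (disodium thiolate-carboxylate in the flask) | SC[C@@H](C)C(=O)O | intermediate
4 | (S)-3-{[(S)-1-methoxy-1-oxobutan-2-yl]sulfanyl}-2-methylpropanoic acid | CC[C@@H](C(=O)OC)SC[C@@H](C)C(=O)O | intermediate
5 | methyl (S)-2-{[(S)-3-hydroxy-2-methylpropyl]sulfanyl}butanoate | CC[C@@H](C(=O)OC)SC[C@@H](C)CO | intermediate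
6 | methyl (S)-2-{[(S)-2-methyl-3-oxopropyl]sulfanyl}butanoate | CC[C@@H](C(=O)OC)SC[C@@H](C)C=O | intermediate
7 | 2-(triphenylphosphoranylidene)propanal | CC(C=O)=P(c1ccccc1)(c1ccccc1)c1ccccc1 | starting material
8 | methyl (S)-2-{[(2S,3E)-2,4-dimethyl-5-oxopent-3-en-1-yl]sulfanyl}butanoate | CC[C@@H](C(=O)OC)SC[C@@H](C)/C=C(\C)C=O | intermediate
9 | methyl (S)-2-{[(2S,3E,5E)-2,4,6-trimethyl-7-oxohepta-3,5-dien-1-yl]sulfanyl}butanoate | CC[C@@H](C(=O)OC)SC[C@@H](C)/C=C(C)/C=C(\C)C=O | intermediate
10 | diethyl [(E)-3-phenylprop-2-en-1-yl]phosphonate | CCOP(=O)(C/C=C/c1ccccc1)OCC | starting material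
11 | methyl (S)-2-{[(2S,3E,5E,7E,9E)-2,4,6-trimethyl-10-phenyldeca-3,5,7,9-tetraen-1-yl]sulfanyl}butanoate | CC[C@@H](C(=O)OC)SC[C@@H](C)/C=C(C)/C=C(C)/C=C/C=C/c1ccccc1 | intermediate
12 | (S)-2-{[(2S,3E,5E,7E,9E)-2,4,6-trimethyl-10-phenyldeca-3,5,7,9-tetraen-1-yl]sulfanyl}butanal | CC[C@@H](C=O)SC[C@@H](C)/C=C(C)/C=C(C)/C=C/C=C/c1ccccc1 | intermediate
13 | (2E,4S)-2-methyl-4-{[(2S,3E,5E,7E,9E)-2,4,6-trimethyl-10-phenyldeca-3,5,7,9-tetraen-1-yl]sulfanyl}hex-2-enal | CC[C@@H](/C=C(\C)C=O)SC[C@@H](C)/C=C(C)/C=C(C)/C=C/C=C/c1ccccc1 | intermediate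
14 | (1S,4S,4aS,7S,8R,8aS)-1-ethyl-4,5,7,8-tetramethyl-7-[(1E,3E)-4-phenylbuta-1,3-dien-1-yl]-3,4,4a,7,8,8a-hexahydro-1H-isothiochromene-8-carbaldehyde | CC[C@@H]1SC[C@@H](C)[C@@H]2C(C)=C[C@](C)(/C=C/C=C/c3ccccc3)[C@](C)(C=O)[C@@H]12 | intermediate
15 | 2-oxide of 14 (sulfoxide, both configurations at sulfur) | CC[C@@H]1S(=O)C[C@@H](C)[C@@H]2C(C)=C[C@](C)(/C=C/C=C/c3ccccc3)[C@](C)(C=O)[C@@H]12 | intermediate
16 | 2,2-dioxide of 14 (sulfone aldehyde) | CC[C@@H]1S(=O)(=O)C[C@@H](C)[C@@H]2C(C)=C[C@](C)(/C=C/C=C/c3ccccc3)[C@](C)(C=O)[C@@H]12 | intermediate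
17 | (1S,4S,4aS,7S,8R,8aS)-1-ethyl-4,5,7,8-tetramethyl-7-[(1E,3E)-4-phenylbuta-1,3-dien-1-yl]-3,4,4a,7,8,8a-hexahydro-1H-isothiochromene-8-carboxylic acid 2,2-dioxide | CC[C@@H]1S(=O)(=O)C[C@@H](C)[C@@H]2C(C)=C[C@](C)(/C=C/C=C/c3ccccc3)[C@](C)(C(=O)O)[C@@H]12 | intermediate
18 | 3-bromo derivative of 17 (potassium salt in the flask; configuration at C3 not defined) | CC[C@@H]1S(=O)(=O)C(Br)[C@@H](C)[C@@H]2C(C)=C[C@](C)(/C=C/C=C/c3ccccc3)[C@](C)(C(=O)O)[C@@H]12 | intermediate
19 | episulfone of 17: thiirane 1,1-dioxide spanning the former C1 and C3, fused to the cyclopentane that is trans-fused to the cyclohexene (potassium salt in the flask) | CCC12C(S1(=O)=O)[C@@H](C)[C@@H]1C(C)=C[C@](C)(/C=C/C=C/c3ccccc3)[C@](C)(C(=O)O)[C@@H]21 | intermediate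
20 | 22-nor-zyggomphic acid B | CCC1=C[C@@H](C)[C@@H]2C(C)=C[C@](C)(/C=C/C=C/c3ccccc3)[C@](C)(C(=O)O)[C@@H]12 | target

Total step count: 12. Longest linear sequence: 12 steps, from 1.

Steps most likely to fail

Step 9. The bond between the two fully substituted carbons may form too slowly, so that 1,5-hydrogen shifts or polymerisation of the polyene compete, or the cis-fused formyl-exo transition state may erode the ring-fusion selectivity. The fallback switches from the thermal pericyclic reaction to the cationic Diels–Alder manifold and sets out from 13. Acetalisation with HC(OMe)3 and pyridinium p-toluenesulfonate in MeOH should give the dimethyl acetal of 13 F1. Catalytic Me3SiOSO2CF3 in CH2Cl2 at −78 °C ionises it to the 1-methoxyallyl cation, a far stronger dienophile, which should cyclise at low temperature through the same trans-fused arrangement to the dimethyl acetal of 14 F2. Hydrolysis with aqueous oxalic acid on silica comes back to the route at 14.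

Step 12. Hydroxide- or difluorocarbene-derived side reactions on the diene, retention of the carboxylate on the basic support, or incomplete 1,3-elimination in the trans-fused sulfone may consume the material. The fallback keeps the ring contraction but runs it stepwise on a protected substrate, setting out from 17. Alkylation of the carboxylate with allyl bromide and K2CO3 in DMF should give the prop-2-en-1-yl ester of 17 F3. Deprotonation with LiN(i-Pr)2 in THF at −78 °C and chlorination with C2Cl6 should give the isolated α-chloro sulfone F4. KOt-Bu in THF at 0 °C should then effect the 1,3-elimination and loss of SO2 to the prop-2-en-1-yl ester of 20 F5. Pd(PPh3)4 with morpholine in THF releases the acid and comes back to the route at 20.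

Step 8. Epimerisation of the α-sulfanyl aldehyde during the slow, warm Wittig reaction would feed the mismatched epimer into the cycloaddition. The fallback sets out from 12, generated and kept cold. A fast Horner–Wadsworth–Emmons reaction with the sodium salt of triethyl 2-phosphonopropanoate (NaH, THF, −78 to 0 °C) should give the ethyl (2E,4S)-enoate F6. Reduction with i-Bu2AlH at −78 °C should give the allylic alcohol F7, and oxidation with MnO2 in CH2Cl2 comes back to the route at 13.

Further compounds
F1 | step 9 | dimethyl acetal of 13: (2E,4S)-1,1-dimethoxy-2-methylhex-2-en-4-yl (2S,3E,5E,7E,9E)-2,4,6-trimethyl-10-phenyldeca-3,5,7,9-tetraen-1-yl sulfide | CC[C@@H](/C=C(\C)C(OC)OC)SC[C@@H](C)/C=C(C)/C=C(C)/C=C/C=C/c1ccccc1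
F2 | step 9 | dimethyl acetal of 14: 8-(dimethoxymethyl) analogue of 14 | CC[C@@H]1SC[C@@H](C)[C@@H]2C(C)=C[C@](C)(/C=C/C=C/c3ccccc3)[C@](C)(C(OC)OC)[C@@H]12
F3 | step 12 | prop-2-en-1-yl ester of 17 | CC[C@@H]1S(=O)(=O)C[C@@H](C)[C@@H]2C(C)=C[C@](C)(/C=C/C=C/c3ccccc3)[C@](C)(C(=O)OCC=C)[C@@H]12
F4 | step 12 | 3-chloro derivative of F3 (configuration at C3 not defined) | CC[C@@H]1S(=O)(=O)C(Cl)[C@@H](C)[C@@H]2C(C)=C[C@](C)(/C=C/C=C/c3ccccc3)[C@](C)(C(=O)OCC=C)[C@@H]12
F5 | step 12 | prop-2-en-1-yl ester of 20 | CCC1=C[C@@H](C)[C@@H]2C(C)=C[C@](C)(/C=C/C=C/c3ccccc3)[C@](C)(C(=O)OCC=C)[C@@H]12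
F6 | step 8 | ethyl (2E,4S)-2-methyl-4-{[(2S,3E,5E,7E,9E)-2,4,6-trimethyl-10-phenyldeca-3,5,7,9-tetraen-1-yl]sulfanyl}hex-2-enoate | CC[C@@H](/C=C(\C)C(=O)OCC)SC[C@@H](C)/C=C(C)/C=C(C)/C=C/C=C/c1ccccc1
F7 | step 8 | (2E,4S)-2-methyl-4-{[(2S,3E,5E,7E,9E)-2,4,6-trimethyl-10-phenyldeca-3,5,7,9-tetraen-1-yl]sulfanyl}hex-2-en-1-ol | CC[C@@H](/C=C(\C)CO)SC[C@@H](C)/C=C(C)/C=C(C)/C=C/C=C/c1ccccc1
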